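**Assumption:** the SMILES is read as a (3S,4S)-trans-lactone whose C4 benzyl ring (ring B) is part of a (2R,3S)-trans-dihydrobenzofuran and whose C3 benzyl ring (ring A) carries a (1S,2S)-anti-1,3-diol arm. Reagents without a compound number are bought. Xc stands for the (4S)-4-benzyl-2-oxo-1,3-oxazolidin-3-yl group and Ar' for 4-benzyloxy-3-methoxyphenyl.

**Retrosynthetic overview**
- Target ⇐ hydrogenolysis of its tri-O-benzyl ether; the open anti-diol arm on ring A ⇐ magnesium-catalysed Evans anti-aldol and borohydride cleavage, run on the finished lactone.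
- trans-Lactone ⇐ benzylation of a 4-substituted butyrolactone with an iodobenzyl bromide; the same bromide supplies ring A and ring B.
- Key step: butyrolactone and trans-dihydrobenzofuran close together in one acid operation from an acyclic triol tert-butyl ester (lactonisation plus debenzylative cycloetherification through the p-alkoxybenzyl cation).
- That triol ester ⇐ one LiBH4 cleavage of a bis-imide ⇐ anti-aldol ⇐ zinc-enolate arylation (one Reformatsky reagent serves both arylations) ⇐ Evans alkylation of a succinyl imide.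
- Ring order: lactone and dihydrobenzofuran together, nothing after. (S)-4-benzyloxazolidin-2-one is the only source of chirality.

**Route**

Step 1
Reactants: 1 5-iodovanillin (4-hydroxy-3-iodo-5-methoxybenzaldehyde)
Product: 2 4-(benzyloxy)-3-iodo-5-methoxybenzaldehyde
Conditions: BnBr, K2CO3, DMF, 60 °C
Reagents that add atoms: benzyl bromide, BrCc1ccccc1
Why: Williamson etherification of the phenoxide; no stereocentre.

Step 2
Reactants: 2 4-(benzyloxy)-3-iodo-5-methoxybenzaldehyde
Product: 3 [4-(benzyloxy)-3-iodo-5-methoxyphenyl]methanol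
Conditions: NaBH4, MeOH/THF, 0 °C
Reagents that add atoms: none
Why: Borohydride reduction of the aldehyde; aryl iodide and benzyl ether are inert.

Step 3
Reactants: 3 [4-(benzyloxy)-3-iodo-5-methoxyphenyl]methanol
Product: 4 4-(benzyloxy)-3-iodo-5-methoxybenzyl bromide
Conditions: PBr3, CH2Cl2, 0 °C
Reagents that add atoms: phosphorus tribromide, BrP(Br)Br
Why: Bromide displaces the phosphite ester of the benzylic alcohol; standard for alkoxybenzyl alcohols.

Step 4
Reactants: 5 4-tert-butoxy-4-oxobutanoic acid (mono-tert-butyl succinate); 6 (S)-4-benzyl-1,3-oxazolidin-2-one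
Product: 8 tert-butyl 4-[(4S)-4-benzyl-2-oxo-1,3-oxazolidin-3-yl]-4-oxobutanoate, via mixed pivalic anhydride 7 (not isolated)
Conditions: t-BuCOCl, Et3N, THF, −20 °C; then 6, LiCl, rt
Reagents that add atoms: none
Why: N-acylation of the oxazolidinone through the mixed anhydride (LiCl/Et3N protocol); the hindered pivaloyl carbonyl is not attacked.

Step 5
Reactants: 8 tert-butyl 4-[(4S)-4-benzyl-2-oxo-1,3-oxazolidin-3-yl]-4-oxobutanoate; 4 4-(benzyloxy)-3-iodo-5-methoxybenzyl bromide
Product: 10 tert-butyl (3S)-3-[4-(benzyloxy)-3-iodo-5-methoxybenzyl]-4-[(4S)-4-benzyl-2-oxo-1,3-oxazolidin-3-yl]-4-oxobutanoate, via sodium Z-enolate 9 (not isolated)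
Conditions: NaN(SiMe3)2, THF, −78 °C; then 4, −78 to −40 °C
Reagents that add atoms: none
Why: Evans asymmetric alkylation; the chelated Z-enolate of the imide (more acidic than the ester) is benzylated on the face opposite the auxiliary benzyl group, which sets C3 as S (the future lactone C4).

Step 6
Reactants: 6 (S)-4-benzyl-1,3-oxazolidin-2-one
Product: 12 (4S)-4-benzyl-3-(bromoacetyl)-1,3-oxazolidin-2-one, via N-lithio oxazolidinone 11 (not isolated)
Conditions: n-BuLi, THF, −78 °C; then BrCH2COBr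
Reagents that add atoms: bromoacetyl bromide, O=C(Br)CBr
Why: N-acylation of the lithiated oxazolidinone with the acid bromide, which reacts at the acyl carbon at low temperature.

Step 7
Reactants: 12 (4S)-4-benzyl-3-(bromoacetyl)-1,3-oxazolidin-2-one
Product: 13 bromozinc enolate of (4S)-3-acetyl-4-benzyl-1,3-oxazolidin-2-one as a titrated THF solution
Conditions: Zn dust (activated with 5 mol% Me3SiCl and 5 mol% BrCH2CH2Br), THF, 0 °C to rt; decanted from excess Zn under argon, titrated with I2, kept at −20 °C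
Reagents that add atoms: zinc, [Zn]
Why: Reformatsky reagent formation by insertion of activated zinc into the α-bromo imide C–Br bond, a pure addition in which every atom of 12 and one zinc atom end up in 13; no stereocentre is formed.

Step 8
Reactants: 10 tert-butyl (3S)-3-[4-(benzyloxy)-3-iodo-5-methoxybenzyl]-4-[(4S)-4-benzyl-2-oxo-1,3-oxazolidin-3-yl]-4-oxobutanoate; 13 bromozinc enolate of (4S)-3-acetyl-4-benzyl-1,3-oxazolidin-2-one
Product: 14 ring-B arylacetyl bis-imide (10 in which the iodine is replaced by CH2C(=O)Xc)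
Conditions: 13 (1.5 equiv), Pd(dba)2 (5 mol%), P(t-Bu)3 (10 mol%), THF, rt to 50 °C
Reagents that add atoms: none
Why: Proposed new method: oxidative addition of the aryl iodide to zerovalent palladium, transmetallation with the weakly basic Reformatsky-type zinc enolate of the N-acetyl oxazolidinone and reductive elimination should give the arylacetyl imide directly, without touching the existing imide or tert-butyl ester; the closest known reaction is the Pd-catalysed α-arylation of zinc enolates of esters and amides (Negishi-type Reformatsky arylation).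

Step 9
Reactants: 14 ring-B arylacetyl bis-imide; 15 4-(benzyloxy)-3-methoxybenzaldehyde (O-benzylvanillin)
Product: 17 (2R,3S)-anti-aldol bis-imide (14 in which the arylacetyl CH2 has become CH bearing (S)-CH(OH)Ar'), via TMS ether 16 (not isolated)
Conditions: 15, MgCl2 (20 mol%), Et3N, Me3SiCl, EtOAc, rt; then Et3N·3HF, THF, 0 °C
Reagents that add atoms: none
Why: Evans magnesium-halide-catalysed direct anti-aldol; only the arylacetyl imide is soft-enolised, its Mg-chelated Z-enolate adds to the aldehyde on the face away from the auxiliary benzyl group to give the (2R,3S) anti adduct, and silylation of the aldolate prevents retro-aldol.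

Step 10
Reactants: 17 (2R,3S)-anti-aldol bis-imide
Product: 18 tert-butyl (3S)-3-{4-(benzyloxy)-3-[(1S,2S)-1-(4-benzyloxy-3-methoxyphenyl)-1,3-dihydroxypropan-2-yl]-5-methoxybenzyl}-4-hydroxybutanoate
Conditions: LiBH4, THF/MeOH, 0 °C to rt
Reagents that add atoms: none
Why: Reductive cleavage of both N-acyloxazolidinones to primary alcohols with LiBH4; the tert-butyl ester is too hindered to react or lactonise, and no stereocentre is touched.

Step 11
Reactants: 18 tert-butyl (3S)-3-{4-(benzyloxy)-3-[(1S,2S)-1-(4-benzyloxy-3-methoxyphenyl)-1,3-dihydroxypropan-2-yl]-5-methoxybenzyl}-4-hydroxybutanoate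
Product: 19 (4S)-4-{[(2R,3S)-2-(4-benzyloxy-3-methoxyphenyl)-3-(hydroxymethyl)-7-methoxy-2,3-dihydro-1-benzofuran-5-yl]methyl}oxolan-2-one
Conditions: CF3CO2H/CH2Cl2 (1:4), pentamethylbenzene (3 equiv), 0 °C to rt; aq. NaHCO3/MeOH work-up
Reagents that add atoms: none
Why: Proposed new method: the acid cleaves the tert-butyl ester so the γ-hydroxy acid lactonises, and ionises the p-benzyloxybenzylic alcohol to a cation that the twisted ortho benzyl ether oxygen of ring B traps in a five-membered closure, the oxonium then passing its benzyl group to pentamethylbenzene; C2 is set trans to the C3 hydroxymethyl (net inversion of the carbinol carbon) by product stability under reversible ionisation; closest known reactions are the acid-mediated phenylcoumaran closure of 2-(2-hydroxyaryl)-1-arylpropane-1,3-diols and dealkylative cyclisations of ortho-alkoxyaryl cations (debenzylative cycloetherification).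

Step 12
Reactants: 19 (4S)-4-{[(2R,3S)-2-(4-benzyloxy-3-methoxyphenyl)-3-(hydroxymethyl)-7-methoxy-2,3-dihydro-1-benzofuran-5-yl]methyl}oxolan-2-one; 4 4-(benzyloxy)-3-iodo-5-methoxybenzyl bromide
Product: 21 (3S,4S)-3-[4-(benzyloxy)-3-iodo-5-methoxybenzyl]-4-{[(2R,3S)-2-(4-benzyloxy-3-methoxyphenyl)-3-(hydroxymethyl)-7-methoxy-2,3-dihydro-1-benzofuran-5-yl]methyl}oxolan-2-one, via dilithio alkoxide-enolate 20 (not isolated)
Conditions: LiN(SiMe3)2 (2.2 equiv), THF, −78 °C; then 4, −78 to −30 °C; H2O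
Reagents that add atoms: none
Why: Lactone enolate alkylation run on the alkoxide–enolate dianion (Fráter–Seebach-type C-selectivity, the lithium alkoxide being a poor nucleophile at low temperature); the bromide enters anti to the C4 substituent, which sets C3 as S (trans).

Step 13
Reactants: 21 (3S,4S)-3-[4-(benzyloxy)-3-iodo-5-methoxybenzyl]-4-{[(2R,3S)-2-(4-benzyloxy-3-methoxyphenyl)-3-(hydroxymethyl)-7-methoxy-2,3-dihydro-1-benzofuran-5-yl]methyl}oxolan-2-one; 13 bromozinc enolate of (4S)-3-acetyl-4-benzyl-1,3-oxazolidin-2-one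
Product: 22 ring-A arylacetyl imide (21 in which the iodine is replaced by CH2C(=O)Xc)
Conditions: 13 (2 equiv, re-titrated), Pd(dba)2 (5 mol%), P(t-Bu)3 (10 mol%), THF, rt to 50 °C
Reagents that add atoms: none
Why: Proposed new method: the same Pd-catalysed arylation of the imide zinc enolate as in step 8, here relying on the known tolerance of zinc enolates for free alcohols and lactones; closest known reaction is the Negishi-type α-arylation of Reformatsky reagents of esters and amides.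

Step 14
Reactants: 22 ring-A arylacetyl imide; 15 4-(benzyloxy)-3-methoxybenzaldehyde
Product: 24 (2R,3S)-anti-aldol imide on ring A (22 in which the arylacetyl CH2 has become CH bearing (S)-CH(OH)Ar'), via bis-TMS ether 23 (not isolated)
Conditions: 15, MgCl2 (20 mol%), Et3N, Me3SiCl (3.5 equiv), EtOAc, rt; then Et3N·3HF, THF, 0 °C
Reagents that add atoms: none
Why: Evans magnesium-halide-catalysed anti-aldol as in step 9 (auxiliary-controlled face, anti through the chelated Z-enolate) sets both centres of the open arm; the lactone α-hydrogen is not enolised under soft enolisation and the free primary alcohol is only silylated in passing.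

Step 15
Reactants: 24 (2R,3S)-anti-aldol imide on ring A
Product: 25 tri-O-benzyl ether of the target (benzyl on the ring-A phenol and on both guaiacyl phenols)
Conditions: NaBH4, THF/H2O (4:1), 0 °C to rt
Reagents that add atoms: none
Why: Chemoselective borohydride reduction of the N-acyloxazolidinone to the primary alcohol, the twisted imide carbonyl being far more electrophilic than the γ-lactone; the acyl (2R,3S) centres become the (1S,2S)-diol by change of priorities only.

Step 16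
Reactants: 25 tri-O-benzyl ether of the target
Product: 26 CNP0186558.3
Conditions: H2 (1 atm), Pd/C (10%), EtOAc/MeOH, rt
Reagents that add atoms: none
Why: Neutral hydrogenolysis of the three aryl benzyl ethers; the dihydrobenzofuran C–O bond, the benzylic secondary alcohol and all six stereocentres are left alone, and no acid or base touches the cyclisation-prone free diol-phenol.

**Compound list**

1 | 5-iodovanillin | COc1cc(C=O)cc(I)c1O | starting material
2 | 4-(benzyloxy)-3-iodo-5-methoxybenzaldehyde | COc1cc(C=O)cc(I)c1OCc1ccccc1 | intermediate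
3 | [4-(benzyloxy)-3-iodo-5-methoxyphenyl]methanol | COc1cc(CO)cc(I)c1OCc1ccccc1 | intermediate
4 | 4-(benzyloxy)-3-iodo-5-methoxybenzyl bromide | COc1cc(CBr)cc(I)c1OCc1ccccc1 | intermediate
5 | 4-tert-butoxy-4-oxobutanoic acid | CC(C)(C)OC(=O)CCC(=O)O | starting material
6 | (S)-4-benzyl-1,3-oxazolidin-2-one | O=C1N[C@@H](Cc2ccccc2)CO1 | starting material
7 | mixed pivalic anhydride of 5 (formed in the flask) | CC(C)(C)OC(=O)CCC(=O)OC(=O)C(C)(C)C | intermediate
8 | tert-butyl 4-[(4S)-4-benzyl-2-oxo-1,3-oxazolidin-3-yl]-4-oxobutanoate | CC(C)(C)OC(=O)CCC(=O)N1[C@@H](Cc2ccccc2)COC1=O | intermediate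
9 | sodium Z-enolate of 8 (formed in the flask) | CC(C)(C)OC(=O)C/C=C(\[O-])N1[C@@H](Cc2ccccc2)COC1=O.[Na+] | intermediate
10 | tert-butyl (3S)-3-[4-(benzyloxy)-3-iodo-5-methoxybenzyl]-4-[(4S)-4-benzyl-2-oxo-1,3-oxazolidin-3-yl]-4-oxobutanoate | CC(C)(C)OC(=O)C[C@H](Cc1cc(OC)c(OCc2ccccc2)c(I)c1)C(=O)N1[C@@H](Cc2ccccc2)COC1=O | intermediate
11 | N-lithio derivative of 6 (formed in the flask) | [Li]N1[C@@H](Cc2ccccc2)COC1=O | intermediate
12 | (4S)-4-benzyl-3-(bromoacetyl)-1,3-oxazolidin-2-one | BrCC(=O)N1[C@@H](Cc2ccccc2)COC1=O | intermediate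
13 | bromozinc enolate of (4S)-3-acetyl-4-benzyl-1,3-oxazolidin-2-one (Reformatsky reagent, THF solution) | Br[Zn]CC(=O)N1[C@@H](Cc2ccccc2)COC1=O | intermediate
14 | ring-B arylacetyl bis-imide; tert-butyl (3S)-3-[4-(benzyloxy)-3-{2-[(4S)-4-benzyl-2-oxo-1,3-oxazolidin-3-yl]-2-oxoethyl}-5-methoxybenzyl]-4-[(4S)-4-benzyl-2-oxo-1,3-oxazolidin-3-yl]-4-oxobutanoate | CC(C)(C)OC(=O)C[C@H](Cc1cc(OC)c(OCc2ccccc2)c(CC(=O)N2[C@@H](Cc3ccccc3)COC2=O)c1)C(=O)N1[C@@H](Cc2ccccc2)COC1=O | intermediate
15 | 4-(benzyloxy)-3-methoxybenzaldehyde | COc1cc(C=O)ccc1OCc1ccccc1 | starting material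
16 | O-TMS ether of 17 (formed in the flask) | COc1cc([C@@H](O[Si](C)(C)C)[C@H](C(=O)N2[C@@H](Cc3ccccc3)COC2=O)c2cc(C[C@@H](CC(=O)OC(C)(C)C)C(=O)N3[C@@H](Cc4ccccc4)COC3=O)cc(OC)c2OCc2ccccc2)ccc1OCc1ccccc1 | intermediate
17 | (2R,3S)-anti-aldol bis-imide; tert-butyl (3S)-3-[4-(benzyloxy)-3-{(2R,3S)-1-[(4S)-4-benzyl-2-oxo-1,3-oxazolidin-3-yl]-3-[4-(benzyloxy)-3-methoxyphenyl]-3-hydroxy-1-oxopropan-2-yl}-5-methoxybenzyl]-4-[(4S)-4-benzyl-2-oxo-1,3-oxazolidin-3-yl]-4-oxobutanoate | COc1cc([C@@H](O)[C@H](C(=O)N2[C@@H](Cc3ccccc3)COC2=O)c2cc(C[C@@H](CC(=O)OC(C)(C)C)C(=O)N3[C@@H](Cc4ccccc4)COC3=O)cc(OC)c2OCc2ccccc2)ccc1OCc1ccccc1 | intermediate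
18 | tert-butyl (3S)-3-{4-(benzyloxy)-3-[(1S,2S)-1-(4-benzyloxy-3-methoxyphenyl)-1,3-dihydroxypropan-2-yl]-5-methoxybenzyl}-4-hydroxybutanoate | COc1cc([C@@H](O)[C@H](CO)c2cc(C[C@@H](CC(=O)OC(C)(C)C)CO)cc(OC)c2OCc2ccccc2)ccc1OCc1ccccc1 | intermediate
19 | (4S)-4-{[(2R,3S)-2-(4-benzyloxy-3-methoxyphenyl)-3-(hydroxymethyl)-7-methoxy-2,3-dihydro-1-benzofuran-5-yl]methyl}oxolan-2-one | O=C1C[C@H](Cc2cc(OC)c3c(c2)[C@@H](CO)[C@H](c2ccc(OCc4ccccc4)c(OC)c2)O3)CO1 | intermediate
20 | dilithio alkoxide-enolate of 19 (formed in the flask) | [Li+].[Li+].[O-]C1=C[C@H](Cc2cc(OC)c3c(c2)[C@@H](C[O-])[C@H](c2ccc(OCc4ccccc4)c(OC)c2)O3)CO1 | intermediate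
21 | (3S,4S)-3-[4-(benzyloxy)-3-iodo-5-methoxybenzyl]-4-{[(2R,3S)-2-(4-benzyloxy-3-methoxyphenyl)-3-(hydroxymethyl)-7-methoxy-2,3-dihydro-1-benzofuran-5-yl]methyl}oxolan-2-one | COc1cc(C[C@@H]2C(=O)OC[C@H]2Cc2cc(OC)c3c(c2)[C@@H](CO)[C@H](c2ccc(OCc4ccccc4)c(OC)c2)O3)cc(I)c1OCc1ccccc1 | intermediate
22 | ring-A arylacetyl imide; (3S,4S)-3-[4-(benzyloxy)-3-{2-[(4S)-4-benzyl-2-oxo-1,3-oxazolidin-3-yl]-2-oxoethyl}-5-methoxybenzyl]-4-{[(2R,3S)-2-(4-benzyloxy-3-methoxyphenyl)-3-(hydroxymethyl)-7-methoxy-2,3-dihydro-1-benzofuran-5-yl]methyl}oxolan-2-one | COc1cc(C[C@@H]2C(=O)OC[C@H]2Cc2cc(OC)c3c(c2)[C@@H](CO)[C@H](c2ccc(OCc4ccccc4)c(OC)c2)O3)cc(CC(=O)N2[C@@H](Cc3ccccc3)COC2=O)c1OCc1ccccc1 | intermediate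
23 | bis-O-TMS ether of 24 (formed in the flask) | COc1cc([C@@H](O[Si](C)(C)C)[C@H](C(=O)N2[C@@H](Cc3ccccc3)COC2=O)c2cc(C[C@@H]3C(=O)OC[C@H]3Cc3cc(OC)c4c(c3)[C@@H](CO[Si](C)(C)C)[C@H](c3ccc(OCc5ccccc5)c(OC)c3)O4)cc(OC)c2OCc2ccccc2)ccc1OCc1ccccc1 | intermediate
24 | (2R,3S)-anti-aldol imide on ring A; (3S,4S)-3-[4-(benzyloxy)-3-{(2R,3S)-1-[(4S)-4-benzyl-2-oxo-1,3-oxazolidin-3-yl]-3-[4-(benzyloxy)-3-methoxyphenyl]-3-hydroxy-1-oxopropan-2-yl}-5-methoxybenzyl]-4-{[(2R,3S)-2-(4-benzyloxy-3-methoxyphenyl)-3-(hydroxymethyl)-7-methoxy-2,3-dihydro-1-benzofuran-5-yl]methyl}oxolan-2-one | COc1cc([C@@H](O)[C@H](C(=O)N2[C@@H](Cc3ccccc3)COC2=O)c2cc(C[C@@H]3C(=O)OC[C@H]3Cc3cc(OC)c4c(c3)[C@@H](CO)[C@H](c3ccc(OCc5ccccc5)c(OC)c3)O4)cc(OC)c2OCc2ccccc2)ccc1OCc1ccccc1 | intermediate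
25 | tri-O-benzyl ether of the target; (3S,4S)-3-[4-(benzyloxy)-3-{(1S,2S)-1-[4-(benzyloxy)-3-methoxyphenyl]-1,3-dihydroxypropan-2-yl}-5-methoxybenzyl]-4-{[(2R,3S)-2-(4-benzyloxy-3-methoxyphenyl)-3-(hydroxymethyl)-7-methoxy-2,3-dihydro-1-benzofuran-5-yl]methyl}oxolan-2-one | COc1cc([C@@H](O)[C@H](CO)c2cc(C[C@@H]3C(=O)OC[C@H]3Cc3cc(OC)c4c(c3)[C@@H](CO)[C@H](c3ccc(OCc5ccccc5)c(OC)c3)O4)cc(OC)c2OCc2ccccc2)ccc1OCc1ccccc1 | intermediate
26 | CNP0186558.3, (3S,4S)-3-{4-hydroxy-3-[(1S,2S)-1,3-dihydroxy-1-(4-hydroxy-3-methoxyphenyl)propan-2-yl]-5-methoxybenzyl}-4-{[(2R,3S)-2-(4-hydroxy-3-methoxyphenyl)-3-(hydroxymethyl)-7-methoxy-2,3-dihydro-1-benzofuran-5-yl]methyl}oxolan-2-one | COc1cc([C@@H](O)[C@H](CO)c2cc(C[C@@H]3C(=O)OC[C@H]3Cc3cc(OC)c4c(c3)[C@@H](CO)[C@H](c3ccc(O)c(OC)c3)O4)cc(OC)c2O)ccc1O | target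

**Step count and risks**

Total steps: 16. Longest linear sequence: 13 steps (1, 2, 3, 5, 8, 9, 10, 11, 12, 13, 14, 15, 16). Steps 4, 6 and 7 are side branches. Bromide 4, zinc reagent 13 and aldehyde 15 are each used twice. Step 7 is run once on a scale that covers steps 8 and 13; the solution is kept cold under argon and re-titrated before step 13, and the step is simply repeated if the titre has fallen.

Three steps most likely to fail:

Step 11 (double ring closure with loss of the ring-B benzyl group). The benzyl ether oxygen is a weaker trap than a phenol, so loss of formaldehyde to a stilbene, elimination with scrambling of the neighbouring centre, or premature loss of the other benzyl group can compete. The fallback sets out from 18. Hydrogenolysis (H2, Pd/C, EtOAc) removes both benzyl ethers and gives the bis-phenol triol tert-butyl ester F1. Dilute acid (catalytic HCl in dioxane, or CF3CO2H/CH2Cl2 at 0 °C) then closes both rings by the classical route: the free p-hydroxybenzyl alcohol goes through its quinone methide to the trans-dihydrobenzofuran while the ester lactonises, giving the phenolic lactone–dihydrobenzofuran F2. Selective phenol benzylation (BnBr, K2CO3, acetone; the primary alcohol does not react) comes back to the route at 19.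

Step 8 (arylation of the imide zinc enolate; the same reaction recurs in step 13). The imide enolate may be too unstable or the hindered aryl iodide too slow. The fallback sets out from 10. Stille allylation (allyltributylstannane, Pd(PPh3)4, toluene, 100 °C) gives the ortho-allyl arene F3. Lemieux–Johnson cleavage (OsO4 cat., NaIO4, 2,6-lutidine, dioxane/H2O) gives the arylacetaldehyde F4, and Pinnick oxidation (NaClO2, NaH2PO4, 2-methyl-2-butene) gives the arylacetic acid F5. Acylation of 6 through the mixed pivalic anhydride (t-BuCOCl, Et3N; then 6, LiCl) comes back to the route at 14.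

Step 15 (imide reduction beside the lactone). Borohydride may over-reduce or open the lactone, or base may trigger retro-aldol. The fallback sets out from 24. LiOH/H2O2 (THF/H2O, 0 °C) removes the auxiliary by hydroperoxide-selective attack at the imide and, after mild acidification, gives the β-hydroxy acid F6 with the lactone re-closed. BH3·SMe2 (THF, 0 °C) then reduces the carboxylic acid much faster than the lactone and comes back to the route at 25.

**Further compounds**

F1 | step 11 | tert-butyl (3S)-4-hydroxy-3-{4-hydroxy-3-[(1S,2S)-1,3-dihydroxy-1-(4-hydroxy-3-methoxyphenyl)propan-2-yl]-5-methoxybenzyl}butanoate | COc1cc([C@@H](O)[C@H](CO)c2cc(C[C@@H](CC(=O)OC(C)(C)C)CO)cc(OC)c2O)ccc1O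
F2 | step 11 | (4S)-4-{[(2R,3S)-2-(4-hydroxy-3-methoxyphenyl)-3-(hydroxymethyl)-7-methoxy-2,3-dihydro-1-benzofuran-5-yl]methyl}oxolan-2-one | O=C1C[C@H](Cc2cc(OC)c3c(c2)[C@@H](CO)[C@H](c2ccc(O)c(OC)c2)O3)CO1
F3 | step 8 | tert-butyl (3S)-3-[3-allyl-4-(benzyloxy)-5-methoxybenzyl]-4-[(4S)-4-benzyl-2-oxo-1,3-oxazolidin-3-yl]-4-oxobutanoate | CC(C)(C)OC(=O)C[C@H](Cc1cc(OC)c(OCc2ccccc2)c(CC=C)c1)C(=O)N1[C@@H](Cc2ccccc2)COC1=O
F4 | step 8 | tert-butyl (3S)-3-[4-(benzyloxy)-3-methoxy-5-(2-oxoethyl)benzyl]-4-[(4S)-4-benzyl-2-oxo-1,3-oxazolidin-3-yl]-4-oxobutanoate | CC(C)(C)OC(=O)C[C@H](Cc1cc(OC)c(OCc2ccccc2)c(CC=O)c1)C(=O)N1[C@@H](Cc2ccccc2)COC1=O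
F5 | step 8 | {2-(benzyloxy)-5-[(2S)-2-{[(4S)-4-benzyl-2-oxo-1,3-oxazolidin-3-yl]carbonyl}-4-tert-butoxy-4-oxobutyl]-3-methoxyphenyl}acetic acid | CC(C)(C)OC(=O)C[C@H](Cc1cc(OC)c(OCc2ccccc2)c(CC(=O)O)c1)C(=O)N1[C@@H](Cc2ccccc2)COC1=O
F6 | step 15 | (2R,3S)-β-hydroxy acid (24 in which the oxazolidinone is replaced by OH) | COc1cc([C@@H](O)[C@H](C(=O)O)c2cc(C[C@@H]3C(=O)OC[C@H]3Cc3cc(OC)c4c(c3)[C@@H](CO)[C@H](c3ccc(OCc5ccccc5)c(OC)c3)O4)cc(OC)c2OCc2ccccc2)ccc1OCc1ccccc1
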